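**Retrosynthetic overview**
- The six-membered ring is closed last by an intramolecular aldol: the α-methoxy cyclopentanone enolate adds to a tethered α-methoxy aldehyde. This gives the bicyclo[3.2.1]octan-8-one, the methoxy bridgehead and the carbinol in one step.
- The keto aldehyde comes from a 2-substituted 4-aryl-5-methoxycyclopentenone by one-pot methylcuprate addition and enolate allylation, which sets the methyl centre and the allyl-bearing quaternary centre from the aryl centre.
- That enone is the union of two six-step fragments: a 2-lithio enone ketal (fragment A) and a chiral C3 triflate that already carries the side-chain OMe and the masked aldehyde (fragment B).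
- Fragment A: (S)-4-silyloxycyclopentenone plus the aryl Grignard (1,4-addition, Rubottom oxidation, methylation, elimination, iodination, ketalisation). Fragment B: (R)-solketal.
- Ring order: the cyclopentane is bought, the arene is brought in intact, and the cyclohexane ring is formed last.

Assumption: 1, 2 and 11 are taken as commercial, and the methoxy-bearing α-carbon of 7–10 and 18–23 is drawn as the trans-to-aryl epimer (this centre is re-set when it is enolised in step 16).

**Fragment A**

Step 1
Reactants: 1 (4S)-4-[(tert-butyldimethylsilyl)oxy]cyclopent-2-en-1-one; 2 3,4,5-trimethoxyphenylmagnesium bromide (THF solution)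
Product: 4 tert-butyldimethyl{[(1S,2R)-2-(3,4,5-trimethoxyphenyl)-4-[(trimethylsilyl)oxy]cyclopent-3-en-1-yl]oxy}silane (silyl enol ether; aryl trans to OTBS), via bromomagnesium enolate 3 (not isolated)
Conditions: CuBr·SMe2 (10 mol %), TMSCl, THF, −78 °C; Et3N quench
Reagents that add atoms: chlorotrimethylsilane, C[Si](C)(C)Cl
Why: Copper-catalysed conjugate (1,4-) addition of the aryl Grignard occurs anti to the 4-silyloxy group, which sets the benzylic stereocentre; TMSCl traps the enolate regiospecifically on the aryl side, where the silyloxy group is not β to the enolate carbon and so is not eliminated.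

Step 2
Reactants: 4 silyl enol ether
Product: 6 (2S,3S,4S)-4-[(tert-butyldimethylsilyl)oxy]-2-hydroxy-3-(3,4,5-trimethoxyphenyl)cyclopentan-1-one, via α-trimethylsilyloxy ketone 5 (not isolated)
Conditions: mCPBA, CH2Cl2, −20 °C; then citric acid, MeOH, 0 °C
Reagents that add atoms: mCPBA, O=C(OO)c1cccc(Cl)c1
Why: Rubottom oxidation: the electron-rich enol ether is epoxidised anti to the neighbouring aryl group much faster than the arene reacts, a 1,4-silyl shift gives 5, and mild methanolysis frees the hydroxyl on the carbon next to the aryl centre.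

Step 3
Reactants: 6 α-hydroxy ketone
Product: 7 (2S,3S,4S)-4-[(tert-butyldimethylsilyl)oxy]-2-methoxy-3-(3,4,5-trimethoxyphenyl)cyclopentan-1-one
Conditions: Me3OBF4, 1,8-bis(dimethylamino)naphthalene, CH2Cl2, rt
Reagents that add atoms: trimethyloxonium tetrafluoroborate, C[O+](C)C.F[B-](F)(F)F
Why: O-Methylation with Meerwein's salt and a non-nucleophilic base avoids alkoxide conditions that would cause α-ketol shift or premature loss of silanol.

Step 4
Reactants: 7 α-methoxy β′-silyloxy ketone
Product: 8 (4S,5S)-5-methoxy-4-(3,4,5-trimethoxyphenyl)cyclopent-2-en-1-one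
Conditions: DBU, CH2Cl2, 0 °C
Reagents that add atoms: none
Why: E1cB β-elimination of the silanol toward the only CH2 α-position gives the enone, so the chirality of 1 is relayed to the aryl-bearing carbon; short contact at 0 °C limits γ-deprotonation.

Step 5
Reactants: 8 enone
Product: 9 (4S,5S)-2-iodo-5-methoxy-4-(3,4,5-trimethoxyphenyl)cyclopent-2-en-1-one
Conditions: I2, pyridine, CH2Cl2, 0 °C → rt
Reagents that add atoms: iodine, II
Why: Johnson α-iodination (Baylis–Hillman-type addition of pyridine, iodination of the enolate, elimination); without an electrophilic activator I2 leaves the trimethoxyarene alone.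

Step 6
Reactants: 9 α-iodo enone
Product: 10 (8S,9S)-6-iodo-9-methoxy-8-(3,4,5-trimethoxyphenyl)-1,4-dioxaspiro[4.4]non-6-ene
Conditions: TMSOCH2CH2OTMS, TMSOTf (cat.), CH2Cl2, −78 → −20 °C
Reagents that add atoms: 1,2-bis(trimethylsilyloxy)ethane, C[Si](C)(C)OCCO[Si](C)(C)C
Why: Noyori ketalisation under aprotic low-temperature conditions; the α-iodo substituent blocks double-bond migration and the allylic–benzylic centre is not disturbed.

**Fragment B**

Step 7
Reactants: 11 [(4R)-2,2-dimethyl-1,3-dioxolan-4-yl]methanol ((R)-solketal)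
Product: 12 (4S)-2,2-dimethyl-1,3-dioxolane-4-carbaldehyde
Conditions: TEMPO (cat.), PhI(OAc)2, CH2Cl2, rt
Reagents that add atoms: none
Why: Oxoammonium (TEMPO) oxidation of the primary alcohol under nearly neutral conditions stops at the aldehyde without epimerising the α-alkoxy centre (the descriptor changes only through CIP priorities).

Step 8
Reactants: 12 (S)-glyceraldehyde acetonide
Product: 13 (2S)-3,3-dimethoxypropane-1,2-diol
Conditions: HC(OMe)3, TsOH (cat.), MeOH, rt
Reagents that add atoms: methanol, CO; trimethyl orthoformate, COC(OC)OC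
Why: Acid-catalysed acetalisation with concurrent methanolysis of the acetonide (transacetalisation) locks the aldehyde as a non-enolisable dimethyl acetal; the stereocentre is not involved.

Step 9
Reactants: 13 diol
Product: 14 (2S)-1,1-dimethoxy-3-(triphenylmethoxy)propan-2-ol
Conditions: TrCl, Et3N, DMAP (cat.), CH2Cl2, rt
Reagents that add atoms: trityl chloride, ClC(c1ccccc1)(c1ccccc1)c1ccccc1
Why: Tritylation (SN1 through the trityl cation) is selective for the primary hydroxyl on steric grounds.

Step 10
Reactants: 14 secondary alcohol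
Product: 15 (2S)-1,1,2-trimethoxy-3-(triphenylmethoxy)propane
Conditions: NaH, MeI, THF, 0 °C → rt
Reagents that add atoms: iodomethane, CI
Why: Williamson ether synthesis; a trityl ether cannot migrate and the acetal is inert to NaH.

Step 11
Reactants: 15 trityl ether
Product: 16 (2S)-2,3,3-trimethoxypropan-1-ol
Conditions: TsOH (cat.), MeOH, rt
Reagents that add atoms: none
Why: Acid-catalysed SN1 methanolysis of the trityl ether; in methanol the dimethyl acetal can only exchange with solvent and so survives.

Step 12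
Reactants: 16 primary alcohol
Product: 17 (2S)-2,3,3-trimethoxypropyl trifluoromethanesulfonate
Conditions: Tf2O, 2,6-lutidine, CH2Cl2, −78 °C
Reagents that add atoms: trifluoromethanesulfonic anhydride, O=S(=O)(OS(=O)(=O)C(F)(F)F)C(F)(F)F
Why: Sulfonylation gives a triflate reactive enough for SN2 at a β-alkoxy carbon at −78 °C; it is used at once.

**Union and endgame**

Step 13
Reactants: 10 iodo ketal; 17 triflate
Product: 20 (4S,5S)-5-methoxy-2-[(2S)-2,3,3-trimethoxypropyl]-4-(3,4,5-trimethoxyphenyl)cyclopent-2-en-1-one, via vinyllithium 18 (not isolated), via alkylated ketal 19 (not isolated)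
Conditions: t-BuLi (2 equiv), THF/Et2O, −78 °C; then 17, −78 → −30 °C; then aq. oxalic acid, THF, 0 °C → rt
Reagents that add atoms: water, O
Why: Iodine–lithium exchange gives a stable α-keto vinyl anion equivalent (β-alkoxide loss would need a cyclic allene) and SN2 alkylation by the primary triflate joins the fragments without touching a stereocentre; the allylic ketone ketal then hydrolyses much faster than the α-alkoxy aldehyde acetal.

Step 14
Reactants: 20 enone
Product: 22 (2R,3R,4S,5S)-5-methoxy-3-methyl-2-(prop-2-en-1-yl)-2-[(2S)-2,3,3-trimethoxypropyl]-4-(3,4,5-trimethoxyphenyl)cyclopentan-1-one, via lithium enolate 21 (not isolated)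
Conditions: Me2CuLi (MeLi, CuI), Et2O, −40 → 0 °C; then allyl iodide, DMPU, THF, −78 → 0 °C
Reagents that add atoms: methyllithium, C[Li] (used as Me2CuLi, [Li+].C[Cu-]C); allyl iodide, C=CCI
Why: Tandem conjugate addition–enolate alkylation (three-component coupling): the Gilman cuprate adds anti to the adjacent aryl group (methyl trans to aryl) and the regiodefined enolate is allylated anti to the new methyl. This places allyl cis to aryl and the side chain cis to methyl at the quaternary carbon.

Step 15
Reactants: 22 keto acetal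
Product: 23 (2S)-2-methoxy-3-[(1R,2R,3S,4S)-4-methoxy-2-methyl-5-oxo-1-(prop-2-en-1-yl)-3-(3,4,5-trimethoxyphenyl)cyclopentyl]propanal
Conditions: TFA, H2O, CHCl3, 0 °C
Reagents that add atoms: water, O
Why: Acid-catalysed acetal hydrolysis; cold aqueous TFA frees the α-methoxy aldehyde without enolising it and leaves ketone, alkene and aryl ethers untouched.

Step 16
Reactants: 23 keto aldehyde
Product: 26 (1S,2S,3S,5R,6R,7S)-2-hydroxy-1,3-dimethoxy-6-methyl-5-(prop-2-en-1-yl)-7-(3,4,5-trimethoxyphenyl)bicyclo[3.2.1]octan-8-one (CNP0275320.2), via magnesium enolate 24 (not isolated), via magnesium aldolate 25 (not isolated)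
Conditions: MgBr2·OEt2, Et3N, CH2Cl2, −20 → 0 °C; aq. NH4Cl
Reagents that add atoms: none
Why: Intramolecular aldol addition by soft enolisation: MgBr2 chelated by the ketone and its α-methoxy group lets Et3N deprotonate the only enolisable ketone α-carbon, and the enolate can reach the aldehyde only on the face carrying the tether (anti to aryl), which fixes the methoxy bridgehead. A chair-like Zimmerman–Traxler-type transition state with Mg bridging both oxygens and the side-chain OMe equatorial gives the axial carbinol cis to that OMe; an epimerised aldehyde would have to put its OMe under the endo methyl and does not compete.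

**Compound list**
1 | (4S)-4-[(tert-butyldimethylsilyl)oxy]cyclopent-2-en-1-one | O=C1C=C[C@@H](O[Si](C)(C)C(C)(C)C)C1 | starting material
2 | 3,4,5-trimethoxyphenylmagnesium bromide | COc1cc([Mg]Br)cc(OC)c1OC | starting material
3 | bromomagnesium enolate of the 1,4-adduct | Br[Mg]OC1=C[C@H](c2cc(OC)c(OC)c(OC)c2)[C@@H](O[Si](C)(C)C(C)(C)C)C1 | intermediate (not isolated)
4 | tert-butyldimethyl{[(1S,2R)-2-(3,4,5-trimethoxyphenyl)-4-[(trimethylsilyl)oxy]cyclopent-3-en-1-yl]oxy}silane | C[Si](C)(C)OC1=C[C@H](c2cc(OC)c(OC)c(OC)c2)[C@@H](O[Si](C)(C)C(C)(C)C)C1 | intermediate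
5 | 2-O-trimethylsilyl ether of 6 | O=C1[C@@H](O[Si](C)(C)C)[C@H](c2cc(OC)c(OC)c(OC)c2)[C@@H](O[Si](C)(C)C(C)(C)C)C1 | intermediate (not isolated)
6 | (2S,3S,4S)-4-[(tert-butyldimethylsilyl)oxy]-2-hydroxy-3-(3,4,5-trimethoxyphenyl)cyclopentan-1-one | O=C1[C@@H](O)[C@H](c2cc(OC)c(OC)c(OC)c2)[C@@H](O[Si](C)(C)C(C)(C)C)C1 | intermediate
7 | (2S,3S,4S)-4-[(tert-butyldimethylsilyl)oxy]-2-methoxy-3-(3,4,5-trimethoxyphenyl)cyclopentan-1-one | O=C1[C@@H](OC)[C@H](c2cc(OC)c(OC)c(OC)c2)[C@@H](O[Si](C)(C)C(C)(C)C)C1 | intermediate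
8 | (4S,5S)-5-methoxy-4-(3,4,5-trimethoxyphenyl)cyclopent-2-en-1-one | O=C1[C@@H](OC)[C@H](c2cc(OC)c(OC)c(OC)c2)C=C1 | intermediate
9 | (4S,5S)-2-iodo-5-methoxy-4-(3,4,5-trimethoxyphenyl)cyclopent-2-en-1-one | O=C1[C@@H](OC)[C@H](c2cc(OC)c(OC)c(OC)c2)C=C1I | intermediate
10 | (8S,9S)-6-iodo-9-methoxy-8-(3,4,5-trimethoxyphenyl)-1,4-dioxaspiro[4.4]non-6-ene | IC1=C[C@@H](c2cc(OC)c(OC)c(OC)c2)[C@H](OC)C13OCCO3 | intermediate
11 | [(4R)-2,2-dimethyl-1,3-dioxolan-4-yl]methanol | OC[C@@H]1COC(C)(C)O1 | starting material
12 | (4S)-2,2-dimethyl-1,3-dioxolane-4-carbaldehyde | O=C[C@@H]1COC(C)(C)O1 | intermediate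
13 | (2S)-3,3-dimethoxypropane-1,2-diol | OC[C@H](O)C(OC)OC | intermediate
14 | (2S)-1,1-dimethoxy-3-(triphenylmethoxy)propan-2-ol | COC(OC)[C@@H](O)COC(c1ccccc1)(c1ccccc1)c1ccccc1 | intermediate
15 | (2S)-1,1,2-trimethoxy-3-(triphenylmethoxy)propane | COC(OC)[C@@H](OC)COC(c1ccccc1)(c1ccccc1)c1ccccc1 | intermediate
16 | (2S)-2,3,3-trimethoxypropan-1-ol | COC(OC)[C@@H](OC)CO | intermediate
17 | (2S)-2,3,3-trimethoxypropyl trifluoromethanesulfonate | COC(OC)[C@@H](OC)COS(=O)(=O)C(F)(F)F | intermediate
18 | vinyllithium from 10 (6-lithio ketal) | [Li]C1=C[C@@H](c2cc(OC)c(OC)c(OC)c2)[C@H](OC)C13OCCO3 | intermediate (not isolated)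
19 | (8S,9S)-9-methoxy-6-[(2S)-2,3,3-trimethoxypropyl]-8-(3,4,5-trimethoxyphenyl)-1,4-dioxaspiro[4.4]non-6-ene | COC(OC)[C@@H](OC)CC1=C[C@@H](c2cc(OC)c(OC)c(OC)c2)[C@H](OC)C13OCCO3 | intermediate (not isolated)
20 | (4S,5S)-5-methoxy-2-[(2S)-2,3,3-trimethoxypropyl]-4-(3,4,5-trimethoxyphenyl)cyclopent-2-en-1-one | O=C1[C@@H](OC)[C@H](c2cc(OC)c(OC)c(OC)c2)C=C1C[C@H](OC)C(OC)OC | intermediate
21 | lithium enolate from methyl addition to 20 | [Li]OC=1[C@@H](OC)[C@H](c2cc(OC)c(OC)c(OC)c2)[C@@H](C)C=1C[C@H](OC)C(OC)OC | intermediate (not isolated)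
22 | (2R,3R,4S,5S)-5-methoxy-3-methyl-2-(prop-2-en-1-yl)-2-[(2S)-2,3,3-trimethoxypropyl]-4-(3,4,5-trimethoxyphenyl)cyclopentan-1-one | O=C1[C@@H](OC)[C@H](c2cc(OC)c(OC)c(OC)c2)[C@@H](C)[C@@]1(CC=C)C[C@H](OC)C(OC)OC | intermediate
23 | (2S)-2-methoxy-3-[(1R,2R,3S,4S)-4-methoxy-2-methyl-5-oxo-1-(prop-2-en-1-yl)-3-(3,4,5-trimethoxyphenyl)cyclopentyl]propanal | O=C1[C@@H](OC)[C@H](c2cc(OC)c(OC)c(OC)c2)[C@@H](C)[C@@]1(CC=C)C[C@H](OC)C=O | intermediate
24 | bromomagnesium enolate of 23 | Br[Mg]OC1=C(OC)[C@H](c2cc(OC)c(OC)c(OC)c2)[C@@H](C)[C@@]1(CC=C)C[C@H](OC)C=O | intermediate (not isolated)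
25 | bromomagnesium aldolate of 26 | C=CC[C@]12C[C@H](OC)[C@H](O[Mg]Br)[C@](OC)(C1=O)[C@H](c1cc(OC)c(OC)c(OC)c1)[C@H]2C | intermediate (not isolated)
26 | (1S,2S,3S,5R,6R,7S)-2-hydroxy-1,3-dimethoxy-6-methyl-5-(prop-2-en-1-yl)-7-(3,4,5-trimethoxyphenyl)bicyclo[3.2.1]octan-8-one | C=CC[C@]12C[C@H](OC)[C@H](O)[C@](OC)(C1=O)[C@H](c1cc(OC)c(OC)c(OC)c1)[C@H]2C | target

**Totals**
Total step count: 16.
Longest linear sequence: 10 steps (steps 1–6 then 13–16; the branch through steps 7–12 then 13–16 is equally long).

**Three steps most likely to fail**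

Step 13. The vinyllithium must displace a β-alkoxy triflate faster than it deprotonates it, and the allylic ketal must hydrolyse before the side-chain acetal. The fallback sets out from 10 and comes back at 19. Diol 13 is closed to the epoxide (2S)-2-(dimethoxymethyl)oxirane F1 with NaH and 1-tosylimidazole in THF; the secondary alkoxide displaces the primary sulfonate, so the stereocentre is untouched. Vinyllithium 18, made from 10 as before, opens F1 at its CH2 terminus in the presence of BF3·OEt2 at −78 °C to give the homoallylic alcohol F2. O-Methylation (NaH, MeI) gives 19, which is hydrolysed to 20 as in step 13.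

Step 14. C-Allylation of a hindered, fully substituted cuprate-derived enolate can be slow. That would allow proton transfer to the acidic methoxy-bearing α′-position (over-allylation) or O-allylation. The fallback sets out from 20 and comes back at 22. After the same Me2CuLi addition, enolate 21 is acylated on oxygen with allyl chloroformate to give the allyl enol carbonate F3, which is isolated. Pd(PPh3)4 (zerovalent palladium, catalytic) in THF at rt then triggers decarboxylative Tsuji allylation; the π-allyl unit is delivered to the regiodefined enolate within the ion pair, anti to the methyl group, to give 22.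

Step 16. The carbinol configuration rests on the magnesium-bridged transition state, which is reasoned rather than precedented here; a freely reversible or non-chelated aldol could give the equatorial C-2 epimer. A corrective oxidation–reduction is not an option, because hydride would attack the C-2 ketone from the open face and give the same wrong epimer. The fallback sets out from 23 and comes back at 26. The epimeric aldol, the (2R)-epimer of 26 F4 (from 23 under the same conditions or with K2CO3 in MeOH), is converted into its triflate F5 with Tf2O and pyridine in CH2Cl2 at −20 °C. Lattrell–Dax displacement with KNO2 in DMF inverts the centre: nitrite attacks along the axial trajectory on the open face away from the two-carbon bridge, and the nitrite ester F6 hydrolyses on work-up to 26. This SN2 is next to a quaternary carbon and is itself uncertain.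

Further compounds
F1 | step 13 | (2S)-2-(dimethoxymethyl)oxirane | COC(OC)[C@@H]1CO1
F2 | step 13 | (2S)-1,1-dimethoxy-3-[(8S,9S)-9-methoxy-8-(3,4,5-trimethoxyphenyl)-1,4-dioxaspiro[4.4]non-6-en-6-yl]propan-2-ol | COC(OC)[C@@H](O)CC1=C[C@@H](c2cc(OC)c(OC)c(OC)c2)[C@H](OC)C13OCCO3
F3 | step 14 | allyl enol carbonate of 21 (allyl (3R,4S,5S)-5-methoxy-3-methyl-2-[(2S)-2,3,3-trimethoxypropyl]-4-(3,4,5-trimethoxyphenyl)cyclopent-1-en-1-yl carbonate) | C=CCOC(=O)OC=1[C@@H](OC)[C@H](c2cc(OC)c(OC)c(OC)c2)[C@@H](C)C=1C[C@H](OC)C(OC)OC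
F4 | step 16 | (2R)-epimer of 26 (equatorial 2-hydroxyl) | C=CC[C@]12C[C@H](OC)[C@@H](O)[C@](OC)(C1=O)[C@H](c1cc(OC)c(OC)c(OC)c1)[C@H]2C
F5 | step 16 | 2-O-trifluoromethanesulfonate of F4 | C=CC[C@]12C[C@H](OC)[C@@H](OS(=O)(=O)C(F)(F)F)[C@](OC)(C1=O)[C@H](c1cc(OC)c(OC)c(OC)c1)[C@H]2C
F6 | step 16 | 2-O-nitrite ester of 26 | C=CC[C@]12C[C@H](OC)[C@H](ON=O)[C@](OC)(C1=O)[C@H](c1cc(OC)c(OC)c(OC)c1)[C@H]2C
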